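**Plan** (chain numbered from the lactone carbonyl C1 to C15, the furan on C15)
- Cuts, in order: C9=C10 (cross-metathesis), O–C4 of the lactone (Baeyer–Villiger), C3–C4 (ring expansion), C4–C(OH) of a cyclopropanol (alkenylmetal plus cyclopropanone), C4=C5 (iodo-olefination of a linalool-derived aldehyde).
- Enabling feature: the γ-lactone ring O–C1–C2–C3–C4 has quaternary C4 (CH3, O) next to carbinol C5. It is therefore the Baeyer–Villiger image of a 2-methyl-2-(1-hydroxyalkyl)cyclobutanone, which is what the C4–C5 epoxide of a (Z)-1-alkenylcyclopropanol gives on a 1,2-shift.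
- Forward: (S)-linalool → aldehyde → (Z)-iodoalkene → alkenylcyclopropanol → epoxide → cyclobutanone (the only carbocycle built) → γ-lactone → desilylation → metathesis with a separately made furyl 1,4-diene (furan ring bought in).
- Stereochemistry: C8 from (S)-linalool; C5 from the face chosen by the Shi ketone; C4 from the same epoxide, inverted in the shift and retained in the oxygen insertion; C12=C13 (E) from syn carboalumination; C9=C10 (E) from the metathesis.

Key step: step 7

Assumption: (S)-linalool of high enantiomeric purity is used, and the facial sense of the epoxidation in step 6 is assigned from the spiro transition-state model for trisubstituted alkenes (D-fructose-derived ketone placing O so that C5 becomes R).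

**Step 1**
Reactants: 1 (S)-(+)-linalool
Product: 2 triethyl{[(3S)-3,7-dimethylocta-1,6-dien-3-yl]oxy}silane
Conditions: TESOTf, 2,6-lutidine, CH2Cl2, −78 → 0 °C
Reagents that add atoms: triethylsilyl trifluoromethanesulfonate, CC[Si](CC)(CC)OS(=O)(=O)C(F)(F)F
Why: Silylation with a silyl triflate and a hindered pyridine base caps the tertiary allylic alcohol without ionising it, and the tertiary TES ether should survive the organometallic and oxidative steps yet fall to fluoride at the end.

**Step 2**
Reactants: 2 triethyl{[(3S)-3,7-dimethylocta-1,6-dien-3-yl]oxy}silane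
Product: 4 (4S)-4-methyl-4-(triethylsilyloxy)hex-5-enal, via secondary ozonide 3 (not isolated)
Conditions: O3 (1 equiv, Sudan Red 7B end point), CH2Cl2, −78 °C; then PPh3, −78 °C → rt
Reagents that add atoms: ozone, [O-][O+]=O
Why: In this selective ozonolysis the electron-rich trisubstituted alkene should react far faster than the monosubstituted vinyl group, which is deactivated by the allylic silyloxy substituent, so one equivalent of ozone and phosphine reduction of the ozonide should leave the vinyl group intact.

**Step 3**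
Reactants: 4 (4S)-4-methyl-4-(triethylsilyloxy)hex-5-enal
Product: 5 (3S,6Z)-7-iodo-3-methyl-3-(triethylsilyloxy)octa-1,6-diene
Conditions: EtPPh3I, n-BuLi, THF, rt; I2, −78 °C; NaHMDS, −20 °C; then 4, −78 → −20 °C
Reagents that add atoms: ethyltriphenylphosphonium iodide, CC[P+](c1ccccc1)(c1ccccc1)c1ccccc1.[I-]; iodine, II
Why: The Stork–Zhao olefination with the α-iodoethylidene ylide is kinetically Z-selective for aliphatic aldehydes, which places iodine cis to the chain, the geometry that later puts the cyclopropanol carbon cis to C6.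

**Step 4**
Reactants: 6 (1-ethoxycyclopropoxy)trimethylsilane
Product: 7 1-ethoxycyclopropan-1-ol
Conditions: MeOH, rt; evaporate, use fresh
Reagents that add atoms: none
Why: Methanolysis of the trimethylsilyl ketal (silyl ether solvolysis) should give the cyclopropanone ethyl hemiacetal, the usual storable precursor of cyclopropanone.

**Step 5**
Reactants: 5 (3S,6Z)-7-iodo-3-methyl-3-(triethylsilyloxy)octa-1,6-diene; 7 1-ethoxycyclopropan-1-ol
Product: 11 1-[(2Z,6S)-6-methyl-6-(triethylsilyloxy)octa-2,7-dien-2-yl]cyclopropan-1-ol, via alkenyllithium 8 (not isolated), via alkenylmagnesium bromide 9 (not isolated), via cyclopropanone 10 (not isolated)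
Conditions: 5, t-BuLi (2.1 equiv), Et2O, −78 °C; MgBr2·OEt2, −78 → 0 °C; add to 7/MeMgBr (1.5 equiv each, THF, 0 °C); rt → 45 °C; aq NH4Cl
Reagents that add atoms: none
Why: Iodine–lithium exchange and transmetalation to magnesium proceed with retention of alkene geometry, and the bromomagnesium salt of the hemiacetal releases cyclopropanone, which the alkenyl Grignard reagent should capture by 1,2-addition (the established addition of vinylic Grignard reagents to cyclopropanone formed in situ).

**Step 6**
Reactants: 11 1-[(2Z,6S)-6-methyl-6-(triethylsilyloxy)octa-2,7-dien-2-yl]cyclopropan-1-ol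
Product: 12 1-[(2R,3R)-2-methyl-3-[(3S)-3-methyl-3-(triethylsilyloxy)pent-4-en-1-yl]oxiran-2-yl]cyclopropan-1-ol
Conditions: D-fructose-derived Shi ketone (0.3 equiv), Oxone, K2CO3, Bu4NHSO4, MeCN–DMM/aq Na2B4O7–EDTA (pH 10.5), 0 °C; extractive work-up, used crude
Reagents that add atoms: potassium peroxymonosulfate (Oxone), [K+].[O-]S(=O)(=O)OO
Why: In the Shi asymmetric epoxidation the chiral dioxirane should add oxygen syn to the trisubstituted Z-alkene through a spiro transition state on the face that makes C5 R (and hence the epoxide carbon C4 R), while the free tertiary hydroxyl is tolerated and the monosubstituted vinyl group is a poor dioxirane substrate.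

**Step 7**
Reactants: 12 1-[(2R,3R)-2-methyl-3-[(3S)-3-methyl-3-(triethylsilyloxy)pent-4-en-1-yl]oxiran-2-yl]cyclopropan-1-ol
Product: 13 (2S)-2-[(1R,4S)-1-hydroxy-4-methyl-4-(triethylsilyloxy)hex-5-en-1-yl]-2-methylcyclobutan-1-one
Conditions: BF3·OEt2 (0.5 equiv), CH2Cl2, −78 °C; aq NaHCO3
Reagents that add atoms: none
Why: Coordination of the Lewis acid to the epoxide oxygen weakens the tertiary C4–O bond, and as it breaks a ring CH2 of the cyclopropanol shifts from the carbinol carbon to C4 anti to the departing oxygen while the carbinol oxygen closes to the ketone, a concerted 1,2-shift that forms C3–C4. The closest known reaction type is the semipinacol rearrangement of 2,3-epoxy alcohols, specifically the acid-promoted ring expansion of epoxides of 1-alkenylcyclopropanols to 2-(1-hydroxyalkyl)cyclobutanones. The four-membered ring closes by ring enlargement and not by cyclisation: the three-membered carbocycle takes up C4 through the 1,2-alkyl shift, driven by release of cyclopropane strain and formation of the carbonyl group. The new quaternary centre C4 is controlled by the epoxide, since migration with inversion turns the (R)-configured epoxide carbon into the (S)-configured ring carbon, while C5 keeps the epoxide oxygen with retention as the R carbinol, so that Z geometry plus epoxide face fix the C4/C5 relationship. The step needs cleavage of C4–O and not C5–O, and carbon migration in place of hydride shift or external capture; the tertiary nature of C4, the electron-releasing cyclopropanol carbon beside it and the equivalence of the two ring CH2 groups secure a single product, and low temperature with substoichiometric Lewis acid should spare the tertiary allylic silyl ether.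

**Step 8**
Reactants: 13 (2S)-2-[(1R,4S)-1-hydroxy-4-methyl-4-(triethylsilyloxy)hex-5-en-1-yl]-2-methylcyclobutan-1-one
Product: 14 (5S)-5-[(1R,4S)-1-hydroxy-4-methyl-4-(triethylsilyloxy)hex-5-en-1-yl]-5-methyloxolan-2-one
Conditions: mCPBA (1.2 equiv), NaHCO3, CH2Cl2, 0 °C
Reagents that add atoms: 3-chloroperoxybenzoic acid, OOC(=O)c1cccc(Cl)c1
Why: Baeyer–Villiger oxidation of the strained cyclobutanone is fast, the more substituted quaternary C4 migrates to oxygen with retention to give the 5,5-disubstituted γ-lactone, and buffered peracid at 0 °C should leave the electron-poor terminal vinyl group untouched.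

**Step 9**
Reactants: 14 (5S)-5-[(1R,4S)-1-hydroxy-4-methyl-4-(triethylsilyloxy)hex-5-en-1-yl]-5-methyloxolan-2-one
Product: 15 (5S)-5-[(1R,4S)-1,4-dihydroxy-4-methylhex-5-en-1-yl]-5-methyloxolan-2-one
Conditions: HF·pyridine, pyridine, THF, 0 °C → rt
Reagents that add atoms: none
Why: Buffered fluoride desilylation cleaves the tertiary TES ether without opening or translactonising the γ-lactone, and it frees the tertiary allylic alcohol, which is a far better metathesis partner than its silyl ether.

**Step 10**
Reactants: 16 pent-1-en-4-yne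
Product: 19 (2E)-3-methylhexa-2,5-dien-1-ol, via alkenylalane 17 (not isolated), via lithium alkenylalanate 18 (not isolated)
Conditions: Me3Al, Cp2ZrCl2 (0.2 equiv), CH2Cl2, 0 °C → rt; n-BuLi, THF, −78 °C; (CH2O)n, −78 °C → rt; aq HCl
Reagents that add atoms: trimethylaluminium, C[Al](C)C; formaldehyde (as paraformaldehyde), C=O
Why: Zirconium-catalysed Negishi carboalumination adds methyl and aluminium syn across the terminal alkyne much faster than across the isolated alkene, and hydroxymethylation of the derived alanate with retention fixes the E trisubstituted alkene that becomes C12=C13.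

**Step 11**
Reactants: 19 (2E)-3-methylhexa-2,5-dien-1-ol
Product: 21 (4E)-6-chloro-4-methylhexa-1,4-diene, via allylic mesylate 20 (not isolated)
Conditions: MsCl, s-collidine, LiCl, DMF, 0 °C
Reagents that add atoms: lithium chloride, [Li+].[Cl-]
Why: Mesylation followed by SN2 displacement with chloride at the primary allylic carbon should give the chloride without allylic transposition or loss of alkene geometry.

**Step 12**
Reactants: 22 3-furanmethanol
Product: 24 3-(chloromethyl)furan, via furylmethyl mesylate 23 (not isolated)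
Conditions: MsCl, s-collidine, LiCl, DMF, 0 °C; used at once
Reagents that add atoms: lithium chloride, [Li+].[Cl-]
Why: The same mesylate–chloride displacement converts the furylmethyl alcohol under buffered conditions, so the acid-sensitive furan never meets free HCl.

**Step 13**
Reactants: 24 3-(chloromethyl)furan; 21 (4E)-6-chloro-4-methylhexa-1,4-diene
Product: 26 3-[(3E)-4-methylhepta-3,6-dien-1-yl]furan, via furylmethylmagnesium chloride 25 (not isolated)
Conditions: Mg, THF, 0 °C → rt; then 21, Li2CuCl4 (3 mol%), THF, 0 °C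
Reagents that add atoms: none
Why: Copper-catalysed coupling of the 3-furylmethyl Grignard reagent with a primary allylic chloride should occur at the α-carbon (SN2) with retention of alkene geometry, a coupling well established for furanoterpene side chains.

**Step 14**
Reactants: 15 (5S)-5-[(1R,4S)-1,4-dihydroxy-4-methylhex-5-en-1-yl]-5-methyloxolan-2-one; 26 3-[(3E)-4-methylhepta-3,6-dien-1-yl]furan
Product: 27 (5S)-5-[(1R,4S,5E,8E)-11-(furan-3-yl)-1,4-dihydroxy-4,8-dimethylundeca-5,8-dien-1-yl]-5-methyloxolan-2-one
Conditions: Hoveyda–Grubbs II (10 mol%), 26 (3 equiv), 1,4-benzoquinone (10 mol%), CH2Cl2, 40 °C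
Reagents that add atoms: none
Why: Olefin cross-metathesis between the free tertiary allylic alcohol and an excess of the unhindered terminal alkene should be selective for the cross product with E geometry at C9=C10, enforced by the quaternary carbinol, while the trisubstituted alkene and the furan are spectators and benzoquinone suppresses migration of the skipped diene.

**Compound list**
1 | (S)-(+)-linalool, (3S)-3,7-dimethylocta-1,6-dien-3-ol | C=C[C@@](C)(O)CCC=C(C)C | starting material
2 | triethyl{[(3S)-3,7-dimethylocta-1,6-dien-3-yl]oxy}silane | C=C[C@@](C)(O[Si](CC)(CC)CC)CCC=C(C)C | intermediate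
3 | 3,3-dimethyl-5-[(3S)-3-methyl-3-(triethylsilyloxy)pent-4-en-1-yl]-1,2,4-trioxolane (ring CH epimers) | C=C[C@@](C)(O[Si](CC)(CC)CC)CCC1OOC(C)(C)O1 | intermediate (not isolated)
4 | (4S)-4-methyl-4-(triethylsilyloxy)hex-5-enal | C=C[C@@](C)(O[Si](CC)(CC)CC)CCC=O | intermediate
5 | (3S,6Z)-7-iodo-3-methyl-3-(triethylsilyloxy)octa-1,6-diene | C=C[C@@](C)(O[Si](CC)(CC)CC)CC/C=C(\I)C | intermediate
6 | (1-ethoxycyclopropoxy)trimethylsilane | CCOC1(CC1)O[Si](C)(C)C | starting material
7 | 1-ethoxycyclopropan-1-ol | CCOC1(O)CC1 | intermediate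
8 | [(2E,6S)-6-methyl-6-(triethylsilyloxy)octa-2,7-dien-2-yl]lithium (lithium cis to the chain) | C=C[C@@](C)(O[Si](CC)(CC)CC)CC/C=C(\[Li])C | intermediate (not isolated)
9 | bromo[(2Z,6S)-6-methyl-6-(triethylsilyloxy)octa-2,7-dien-2-yl]magnesium | C=C[C@@](C)(O[Si](CC)(CC)CC)CC/C=C(\[Mg]Br)C | intermediate (not isolated)
10 | cyclopropanone | O=C1CC1 | intermediate (not isolated)
11 | 1-[(2Z,6S)-6-methyl-6-(triethylsilyloxy)octa-2,7-dien-2-yl]cyclopropan-1-ol | C=C[C@@](C)(O[Si](CC)(CC)CC)CC/C=C(/C)C1(O)CC1 | intermediate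
12 | 1-[(2R,3R)-2-methyl-3-[(3S)-3-methyl-3-(triethylsilyloxy)pent-4-en-1-yl]oxiran-2-yl]cyclopropan-1-ol | C=C[C@@](C)(O[Si](CC)(CC)CC)CC[C@H]1O[C@@]1(C)C1(O)CC1 | intermediate
13 | (2S)-2-[(1R,4S)-1-hydroxy-4-methyl-4-(triethylsilyloxy)hex-5-en-1-yl]-2-methylcyclobutan-1-one | C=C[C@@](C)(O[Si](CC)(CC)CC)CC[C@@H](O)[C@]1(C)CCC1=O | intermediate
14 | (5S)-5-[(1R,4S)-1-hydroxy-4-methyl-4-(triethylsilyloxy)hex-5-en-1-yl]-5-methyloxolan-2-one | C=C[C@@](C)(O[Si](CC)(CC)CC)CC[C@@H](O)[C@]1(C)CCC(=O)O1 | intermediate
15 | (5S)-5-[(1R,4S)-1,4-dihydroxy-4-methylhex-5-en-1-yl]-5-methyloxolan-2-one | C=C[C@@](C)(O)CC[C@@H](O)[C@]1(C)CCC(=O)O1 | intermediate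
16 | pent-1-en-4-yne | C=CCC#C | starting material
17 | dimethyl[(1E)-2-methylpenta-1,4-dien-1-yl]alumane | C=CC/C(C)=C/[Al](C)C | intermediate (not isolated)
18 | lithium butyl(dimethyl)[(1E)-2-methylpenta-1,4-dien-1-yl]aluminate | [Li+].CCCC[Al-](C)(C)/C=C(\C)CC=C | intermediate (not isolated)
19 | (2E)-3-methylhexa-2,5-dien-1-ol | C=CC/C(C)=C/CO | intermediate
20 | (2E)-3-methylhexa-2,5-dien-1-yl methanesulfonate | C=CC/C(C)=C/COS(C)(=O)=O | intermediate (not isolated)
21 | (4E)-6-chloro-4-methylhexa-1,4-diene | C=CC/C(C)=C/CCl | intermediate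
22 | 3-furanmethanol | OCc1ccoc1 | starting material
23 | furan-3-ylmethyl methanesulfonate | CS(=O)(=O)OCc1ccoc1 | intermediate (not isolated)
24 | 3-(chloromethyl)furan | ClCc1ccoc1 | intermediate
25 | chloro(furan-3-ylmethyl)magnesium | Cl[Mg]Cc1ccoc1 | intermediate (not isolated)
26 | 3-[(3E)-4-methylhepta-3,6-dien-1-yl]furan | C=CC/C(C)=C/CCc1ccoc1 | intermediate
27 | (5S)-5-[(1R,4S,5E,8E)-11-(furan-3-yl)-1,4-dihydroxy-4,8-dimethylundeca-5,8-dien-1-yl]-5-methyloxolan-2-one (CNP0151262.1) | C/C(=C\CCc1ccoc1)C/C=C/[C@@](C)(O)CC[C@@H](O)[C@]1(C)CCC(=O)O1 | target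

**Step count**
Total: 14 steps. Longest linear sequence: 9 steps from (S)-linalool (steps 1, 2, 3, 5, 6, 7, 8, 9, 14).

**Steps most likely to fail**

Step 6. The epoxidation may show poor facial selectivity or stall on the hindered Z-alkene that carries a free tertiary cyclopropanol, and the cyclopropanol may open under the basic oxidising medium. The fallback sets out from aldehyde 4 and builds the C4/C5 pair by oxygen attack instead of carbon migration. Addition of isopropenylmagnesium bromide (THF, −78 °C) should give the allylic alcohol (6S)-2,6-dimethyl-6-(triethylsilyloxy)octa-1,7-dien-3-ol F1 as a mixture of carbinol epimers, which does not matter. Johnson–Claisen rearrangement with triethyl orthoacetate and catalytic propionic acid (140 °C) should give ethyl (4E,8S)-4,8-dimethyl-8-(triethylsilyloxy)deca-4,9-dienoate F2 through a chair transition state. Shi epoxidation of this unhindered E-trisubstituted alkene with the same D-fructose-derived ketone should give ethyl 3-[(2R,3R)-2-methyl-3-[(3S)-3-methyl-3-(triethylsilyloxy)pent-4-en-1-yl]oxiran-2-yl]propanoate F3. Saponification (LiOH, THF/H2O) and mild acidification give 3-[(2R,3R)-2-methyl-3-[(3S)-3-methyl-3-(triethylsilyloxy)pent-4-en-1-yl]oxiran-2-yl]propanoic acid F4, not isolated, whose carboxyl group opens the epoxide at tertiary C4 in 5-exo fashion with inversion. This comes back to the route at lactone 14, before step 9.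

Step 5. The addition may give low conversion because cyclopropanone formed in situ oligomerises or the alkenylmetal is quenched by the hemiacetal. The fallback sets out from iodide 5 and closes the three-membered ring after the C–C bond is made. Alkenyllithium 8, generated as in step 5, is added to 1,3-dichloroacetone (Et2O, −78 °C) to give (3Z,7S)-1-chloro-2-(chloromethyl)-3,7-dimethyl-7-(triethylsilyloxy)nona-3,8-dien-2-ol F5. Deprotonation and reduction with lithium naphthalenide (THF, −78 °C) should effect reductive 1,3-closure, the known dichloroacetone route to 1-substituted cyclopropanols. This comes back to the route at cyclopropanol 11, before step 6.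

Step 14. The metathesis may suffer slow turnover at the quaternary allylic carbinol, homodimerisation of the diene and migration of its skipped double bonds. The fallback sets out from lactone 14 and from Grignard reagent 25 and joins C10–C11 by cross-coupling.
- Lactone side: silylation of C5–OH (TESOTf, 2,6-lutidine) gives (5S)-5-methyl-5-[(1R,4S)-4-methyl-1,4-bis(triethylsilyloxy)hex-5-en-1-yl]oxolan-2-one F6. Ozonolysis of the vinyl group passes through the ozonide (5S)-5-methyl-5-[(1R,4S)-4-methyl-1,4-bis(triethylsilyloxy)-4-(1,2,4-trioxolan-3-yl)butyl]oxolan-2-one F7, not isolated, and PPh3 reduction gives (2S,5R)-2-methyl-5-[(2S)-2-methyl-5-oxooxolan-2-yl]-2,5-bis(triethylsilyloxy)pentanal F8. Chromium-mediated Takai-type olefination (Cl2CHBpin, CrCl2, LiI, THF) should give the E alkenylboronate (5S)-5-methyl-5-[(1R,4S,5E)-4-methyl-6-(4,4,5,5-tetramethyl-1,3,2-dioxaborolan-2-yl)-1,4-bis(triethylsilyloxy)hex-5-en-1-yl]oxolan-2-one F9.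
- Furan side: copper-catalysed SN2′ opening of 2-methyl-2-vinyloxirane by 25 (CuI cat., THF, −30 °C) should give (2E)-5-(furan-3-yl)-2-methylpent-2-en-1-ol F10, and methyl chloroformate/pyridine gives (2E)-5-(furan-3-yl)-2-methylpent-2-en-1-yl methyl carbonate F11.
- Union: palladium-catalysed allyl–alkenyl Suzuki–Miyaura coupling of F9 with F11 (Pd(PPh3)4, THF, 50 °C) at the unhindered allyl terminus should give (5S)-5-[(1R,4S,5E,8E)-11-(furan-3-yl)-4,8-dimethyl-1,4-bis(triethylsilyloxy)undeca-5,8-dien-1-yl]-5-methyloxolan-2-one F12. HF·pyridine then removes both silyl groups, and this comes back to the route at target 27.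

**Further compounds**
F1 | step 6 | (6S)-2,6-dimethyl-6-(triethylsilyloxy)octa-1,7-dien-3-ol | C=C[C@@](C)(O[Si](CC)(CC)CC)CCC(O)C(C)=C
F2 | step 6 | ethyl (4E,8S)-4,8-dimethyl-8-(triethylsilyloxy)deca-4,9-dienoate | C=C[C@@](C)(O[Si](CC)(CC)CC)CC/C=C(\C)CCC(=O)OCC
F3 | step 6 | ethyl 3-[(2R,3R)-2-methyl-3-[(3S)-3-methyl-3-(triethylsilyloxy)pent-4-en-1-yl]oxiran-2-yl]propanoate | C=C[C@@](C)(O[Si](CC)(CC)CC)CC[C@H]1O[C@]1(C)CCC(=O)OCC
F4 | step 6 | 3-[(2R,3R)-2-methyl-3-[(3S)-3-methyl-3-(triethylsilyloxy)pent-4-en-1-yl]oxiran-2-yl]propanoic acid | C=C[C@@](C)(O[Si](CC)(CC)CC)CC[C@H]1O[C@]1(C)CCC(=O)O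
F5 | step 5 | (3Z,7S)-1-chloro-2-(chloromethyl)-3,7-dimethyl-7-(triethylsilyloxy)nona-3,8-dien-2-ol | C=C[C@@](C)(O[Si](CC)(CC)CC)CC/C=C(/C)C(O)(CCl)CCl
F6 | step 14 | (5S)-5-methyl-5-[(1R,4S)-4-methyl-1,4-bis(triethylsilyloxy)hex-5-en-1-yl]oxolan-2-one | C=C[C@@](C)(O[Si](CC)(CC)CC)CC[C@@H](O[Si](CC)(CC)CC)[C@]1(C)CCC(=O)O1
F7 | step 14 | (5S)-5-methyl-5-[(1R,4S)-4-methyl-1,4-bis(triethylsilyloxy)-4-(1,2,4-trioxolan-3-yl)butyl]oxolan-2-one (trioxolane CH epimers) | C1OOC(O1)[C@@](C)(O[Si](CC)(CC)CC)CC[C@@H](O[Si](CC)(CC)CC)[C@]2(C)CCC(=O)O2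
F8 | step 14 | (2S,5R)-2-methyl-5-[(2S)-2-methyl-5-oxooxolan-2-yl]-2,5-bis(triethylsilyloxy)pentanal | O=C[C@@](C)(O[Si](CC)(CC)CC)CC[C@@H](O[Si](CC)(CC)CC)[C@]1(C)CCC(=O)O1
F9 | step 14 | (5S)-5-methyl-5-[(1R,4S,5E)-4-methyl-6-(4,4,5,5-tetramethyl-1,3,2-dioxaborolan-2-yl)-1,4-bis(triethylsilyloxy)hex-5-en-1-yl]oxolan-2-one | CC1(C)OB(/C=C/[C@@](C)(O[Si](CC)(CC)CC)CC[C@@H](O[Si](CC)(CC)CC)[C@]2(C)CCC(=O)O2)OC1(C)C
F10 | step 14 | (2E)-5-(furan-3-yl)-2-methylpent-2-en-1-ol | OC/C(C)=C/CCc1ccoc1
F11 | step 14 | (2E)-5-(furan-3-yl)-2-methylpent-2-en-1-yl methyl carbonate | COC(=O)OC/C(C)=C/CCc1ccoc1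
F12 | step 14 | (5S)-5-[(1R,4S,5E,8E)-11-(furan-3-yl)-4,8-dimethyl-1,4-bis(triethylsilyloxy)undeca-5,8-dien-1-yl]-5-methyloxolan-2-one | C/C(=C\CCc1ccoc1)C/C=C/[C@@](C)(O[Si](CC)(CC)CC)CC[C@@H](O[Si](CC)(CC)CC)[C@]1(C)CCC(=O)O1
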